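**Retrosynthetic overview**
- Target ⇐ hydrogenolysis of the phenolic benzyl ether of the fully substituted oxolane.
- C–H at the trimethoxyphenyl carbon ⇐ hydride reduction of the oxocarbenium ion from a cyclic hemiketal; hemiketal ⇐ 3,4,5-trimethoxyphenyllithium + a 3,4-trans-4,5-cis γ-butyrolactone.
- Lactone C3 methyl ⇐ enolate methylation of the cis-4-methyl-5-aryl lactone.
- Key C–C bond (lactone C4–C5) ⇐ carbene-bound homoenolate of crotonaldehyde (β-carbon as nucleophile) + formyl carbon of the protected aryl aldehyde, with lactonisation in the same step.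
- Ring order: the oxolane is the only ring built, closed as the lactone in step 1 and kept to the end; both benzene rings are bought.

Assumption: the aldehyde is bought as its benzyl ether, and the enantiomer of the triazolium catalyst that gives the (4S,5R)-lactone is chosen from the outcome of a first run; both salts are commercial.

**Step 1**
Reactants: 1 3-(benzyloxy)-4,5-dimethoxybenzaldehyde; 2 (E)-but-2-enal (crotonaldehyde)
Product: 4 (4S,5R)-5-[3-(benzyloxy)-4,5-dimethoxyphenyl]-4-methyloxolan-2-one, via Breslow homoenolate 3 (not isolated)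
Conditions: cis-2-mesityl-5a,10b-dihydro-4H,6H-indeno[2,1-b][1,2,4]triazolo[4,3-d][1,4]oxazin-2-ium chloride (10 mol%, the enantiomer that gives (4S,5R)-4), DBU (10 mol%), LiCl (1 equiv), THF, 23 °C, 2 (2 equiv) added over 8 h
Reagents that add atoms: none
Why: Proposed new method: the carbene adds to the formyl group of 2 and proton transfer gives the catalyst-bound homoenolate 3, whose normally electrophilic β-carbon attacks the Li+-activated formyl carbon of 1 from the face left open by the indane wall (sets C4) through a closed, OH/Li-bridged transition state that puts aryl and methyl cis (sets C5), after which tautomerisation to the acyl azolium and O-acylation close the lactone and free the carbene; the closest known reactions are the racemic N-mesityl-carbene-catalysed enal/aryl aldehyde [3+2] annulation to cis-γ-butyrolactones (conjugate umpolung) and enantioselective homoenolate additions of the same triazolium family to activated carbonyl acceptors.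

**Step 2**
Reactants: 4 (4S,5R)-5-[3-(benzyloxy)-4,5-dimethoxyphenyl]-4-methyloxolan-2-one
Product: 6 (3S,4S,5R)-5-[3-(benzyloxy)-4,5-dimethoxyphenyl]-3,4-dimethyloxolan-2-one, via lithium enolate 5 (not isolated)
Conditions: LiN(SiMe3)2 (1.1 equiv), THF, −78 °C, 45 min; MeI (3 equiv), −78 to −45 °C
Reagents that add atoms: iodomethane, CI
Why: Enolate alkylation: the lithium enolate 5 is methylated on the face opposite the cis C4-methyl and C5-aryl groups, so the new methyl is installed 3,4-trans (3S), the kinetic outcome coinciding with the thermodynamic preference.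

**Step 3**
Reactants: 6 (3S,4S,5R)-5-[3-(benzyloxy)-4,5-dimethoxyphenyl]-3,4-dimethyloxolan-2-one; 7 5-bromo-1,2,3-trimethoxybenzene
Product: 9 (3S,4S,5R)-5-[3-(benzyloxy)-4,5-dimethoxyphenyl]-3,4-dimethyl-2-(3,4,5-trimethoxyphenyl)oxolan-2-ol, via aryllithium 8 (not isolated)
Conditions: 7 (1.3 equiv), n-BuLi (1.25 equiv), THF, −78 °C, 30 min; then 6, −78 °C, 1 h; AcOH quench at −78 °C
Reagents that add atoms: none
Why: Bromine–lithium exchange gives aryllithium 8, which adds once to the lactone carbonyl because the tetrahedral lithium hemiketalate is stable at −78 °C (lactone-to-lactol aryl addition), and the cold acetic acid quench returns the hemiketal without epimerising C3; the anomeric centre formed is irrelevant because step 4 flattens it.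

**Step 4**
Reactants: 9 (3S,4S,5R)-5-[3-(benzyloxy)-4,5-dimethoxyphenyl]-3,4-dimethyl-2-(3,4,5-trimethoxyphenyl)oxolan-2-ol
Product: 11 (2R,3S,4S,5S)-2-[3-(benzyloxy)-4,5-dimethoxyphenyl]-3,4-dimethyl-5-(3,4,5-trimethoxyphenyl)oxolane, via oxocarbenium ion 10 (not isolated)
Conditions: Et3SiH (3 equiv), BF3·OEt2 (2 equiv), CH2Cl2, −78 to −50 °C; Et3N then aq NaHCO3 quench cold
Reagents that add atoms: none
Why: Reductive deoxygenation of the hemiketal (ionic hydrogenation): BF3 ionises 9 to the aryl-stabilised oxocarbenium ion 10 and Et3SiH delivers hydride by inside attack on the envelope, on the face that carries only the C3 methyl and is opposite the C4 methyl and the C5 aryl, so the trimethoxyphenyl group ends trans to its neighbouring methyl and cis to the other aryl (new centre S), while the low temperature keeps the existing benzylic C–O bond from ionising.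

**Step 5**
Reactants: 11 (2R,3S,4S,5S)-2-[3-(benzyloxy)-4,5-dimethoxyphenyl]-3,4-dimethyl-5-(3,4,5-trimethoxyphenyl)oxolane
Product: 12 5-[(2R,3S,4S,5S)-3,4-dimethyl-5-(3,4,5-trimethoxyphenyl)oxolan-2-yl]-2,3-dimethoxyphenol (CNP0293669.2)
Conditions: H2 (1 atm), 10% Pd/C, EtOAc, 23 °C
Reagents that add atoms: none
Why: Hydrogenolysis of the phenolic benzyl ether over Pd/C in neutral ethyl acetate is far faster than cleavage of the dialkyl benzylic C–O bonds of the oxolane, so the ring and its four stereocentres are untouched.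

**Compound list**
1 | 3-(benzyloxy)-4,5-dimethoxybenzaldehyde | COc1cc(C=O)cc(OCc2ccccc2)c1OC | starting material
2 | (E)-but-2-enal | C/C=C/C=O | starting material
3 | catalyst-bound homoenolate (Breslow-type dienaminol of 2 on one enantiomer of the cis-fused triazolylidene carbene, drawn without stereodescriptors) | C/C=C/C(O)=C1N(c2c(C)cc(C)cc2C)N=C2COC3Cc4ccccc4C3N12 | intermediate
4 | (4S,5R)-5-[3-(benzyloxy)-4,5-dimethoxyphenyl]-4-methyloxolan-2-one (4,5-cis) | COc1cc([C@@H]2OC(=O)C[C@@H]2C)cc(OCc3ccccc3)c1OC | intermediate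
5 | lithium enolate of 4 | COc1cc([C@@H]2OC([O-])=C[C@@H]2C)cc(OCc3ccccc3)c1OC.[Li+] | intermediate
6 | (3S,4S,5R)-5-[3-(benzyloxy)-4,5-dimethoxyphenyl]-3,4-dimethyloxolan-2-one (3,4-trans-4,5-cis) | COc1cc([C@@H]2OC(=O)[C@@H](C)[C@@H]2C)cc(OCc3ccccc3)c1OC | intermediate
7 | 5-bromo-1,2,3-trimethoxybenzene | COc1cc(Br)cc(OC)c1OC | starting material
8 | (3,4,5-trimethoxyphenyl)lithium | [Li]c1cc(OC)c(OC)c(OC)c1 | intermediate
9 | (3S,4S,5R)-5-[3-(benzyloxy)-4,5-dimethoxyphenyl]-3,4-dimethyl-2-(3,4,5-trimethoxyphenyl)oxolan-2-ol (anomer mixture, in equilibrium with the open γ-hydroxy ketone) | COc1cc([C@@H]2OC(O)(c3cc(OC)c(OC)c(OC)c3)[C@@H](C)[C@@H]2C)cc(OCc4ccccc4)c1OC | intermediate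
10 | (3S,4S,5R)-5-[3-(benzyloxy)-4,5-dimethoxyphenyl]-3,4-dimethyl-2-(3,4,5-trimethoxyphenyl)-4,5-dihydro-3H-furan-1-ium hydroxytrifluoroborate | COc1cc([C@@H]2[O+]=C(c3cc(OC)c(OC)c(OC)c3)[C@@H](C)[C@@H]2C)cc(OCc4ccccc4)c1OC.O[B-](F)(F)F | intermediate
11 | (2R,3S,4S,5S)-2-[3-(benzyloxy)-4,5-dimethoxyphenyl]-3,4-dimethyl-5-(3,4,5-trimethoxyphenyl)oxolane | COc1cc([C@@H]2O[C@H](c3cc(OC)c(OC)c(OC)c3)[C@@H](C)[C@@H]2C)cc(OCc4ccccc4)c1OC | intermediate
12 | 5-[(2R,3S,4S,5S)-3,4-dimethyl-5-(3,4,5-trimethoxyphenyl)oxolan-2-yl]-2,3-dimethoxyphenol | COc1cc([C@@H]2O[C@H](c3cc(OC)c(OC)c(OC)c3)[C@@H](C)[C@@H]2C)cc(O)c1OC | target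

**Totals**
Total step count: 5. Longest linear sequence: 5 steps (1 or 2 to 12).

**Steps most likely to fail**

Step 1 is the riskiest. The enantioselective version with an unactivated, fairly electron-rich aryl aldehyde is unproven. Likely problems are modest ee, a cis:trans ratio near 4:1, and self-annulation of crotonaldehyde. The fallback sets out from 1 and returns at 4. Brown crotylboration of 1 uses (Z)-crotyl-B(Ipc)2, made from cis-2-butene, n-BuLi/KOt-Bu and (+)-Ipc2BOMe (the antipode from (−)-α-pinene, which attacks the Re face of aryl aldehydes), in THF at −78 °C with NaOH/H2O2 work-up. It gives the syn homoallylic alcohol (1R,2S)-1-[3-(benzyloxy)-4,5-dimethoxyphenyl]-2-methylbut-3-en-1-ol F1. Hydroboration with 9-BBN and NaOH/H2O2 oxidation gives (1R,2S)-1-[3-(benzyloxy)-4,5-dimethoxyphenyl]-2-methylbutane-1,4-diol F2. TEMPO (cat.)/PhI(OAc)2 in CH2Cl2 oxidises the primary alcohol and the lactol that forms, giving lactone 4.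

Step 4 is second. Hydride could enter the wrong face, or BF3 could ionise the existing benzylic C–O bond and drift the material towards the all-trans isomer or a ring-opened product. The fallback sets out from 9 and returns at 11, closing the ring by C–O bond formation without a Lewis acid. TESCl/imidazole in DMF traps the open-chain tautomer of 9 as (2S,3S,4R)-4-[3-(benzyloxy)-4,5-dimethoxyphenyl]-2,3-dimethyl-4-[(triethylsilyl)oxy]-1-(3,4,5-trimethoxyphenyl)butan-1-one F3. Reagent-controlled reduction with Me-CBS (cat., of the handedness that delivers 1R)/BH3·SMe2 gives (1R,2S,3S,4R)-4-[3-(benzyloxy)-4,5-dimethoxyphenyl]-2,3-dimethyl-4-[(triethylsilyl)oxy]-1-(3,4,5-trimethoxyphenyl)butan-1-ol F4. MsCl/Et3N at −20 °C gives (1R,2S,3S,4R)-4-[3-(benzyloxy)-4,5-dimethoxyphenyl]-2,3-dimethyl-4-[(triethylsilyl)oxy]-1-(3,4,5-trimethoxyphenyl)butyl methanesulfonate F5, used crude. TBAF then frees the alkoxide, which displaces the mesylate with inversion to give 11; if the mesylate ionises instead, closure still favours the same trans aryl/methyl ring.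

Step 3 is third. The aryllithium could add twice, or enolise the lactone, which on quench would return C3-epimerised lactone. The fallback sets out from 6 and returns at 9. MeNH(OMe)·HCl/AlMe3 in CH2Cl2 at 0 °C opens the lactone to (2S,3S,4R)-4-[3-(benzyloxy)-4,5-dimethoxyphenyl]-4-hydroxy-N-methoxy-N,2,3-trimethylbutanamide F6. It is silylated at once with TBSOTf/2,6-lutidine to (2S,3S,4R)-4-[3-(benzyloxy)-4,5-dimethoxyphenyl]-4-[(tert-butyldimethylsilyl)oxy]-N-methoxy-N,2,3-trimethylbutanamide F7. Aryllithium 8 in THF at −78 °C stops cleanly at the ketone (2S,3S,4R)-4-[3-(benzyloxy)-4,5-dimethoxyphenyl]-4-[(tert-butyldimethylsilyl)oxy]-2,3-dimethyl-1-(3,4,5-trimethoxyphenyl)butan-1-one F8. HF·pyridine in THF removes the silyl group and the hydroxy ketone closes to hemiketal 9.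

**Further compounds**
F1 | step 1 | (1R,2S)-1-[3-(benzyloxy)-4,5-dimethoxyphenyl]-2-methylbut-3-en-1-ol | COc1cc([C@H](O)[C@@H](C)C=C)cc(OCc2ccccc2)c1OC
F2 | step 1 | (1R,2S)-1-[3-(benzyloxy)-4,5-dimethoxyphenyl]-2-methylbutane-1,4-diol | COc1cc([C@H](O)[C@@H](C)CCO)cc(OCc2ccccc2)c1OC
F3 | step 4 | (2S,3S,4R)-4-[3-(benzyloxy)-4,5-dimethoxyphenyl]-2,3-dimethyl-4-[(triethylsilyl)oxy]-1-(3,4,5-trimethoxyphenyl)butan-1-one | COc1cc([C@H](O[Si](CC)(CC)CC)[C@@H](C)[C@H](C)C(=O)c2cc(OC)c(OC)c(OC)c2)cc(OCc3ccccc3)c1OC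
F4 | step 4 | (1R,2S,3S,4R)-4-[3-(benzyloxy)-4,5-dimethoxyphenyl]-2,3-dimethyl-4-[(triethylsilyl)oxy]-1-(3,4,5-trimethoxyphenyl)butan-1-ol | COc1cc([C@H](O[Si](CC)(CC)CC)[C@@H](C)[C@H](C)[C@@H](O)c2cc(OC)c(OC)c(OC)c2)cc(OCc3ccccc3)c1OC
F5 | step 4 | (1R,2S,3S,4R)-4-[3-(benzyloxy)-4,5-dimethoxyphenyl]-2,3-dimethyl-4-[(triethylsilyl)oxy]-1-(3,4,5-trimethoxyphenyl)butyl methanesulfonate | COc1cc([C@H](O[Si](CC)(CC)CC)[C@@H](C)[C@H](C)[C@@H](OS(C)(=O)=O)c2cc(OC)c(OC)c(OC)c2)cc(OCc3ccccc3)c1OC
F6 | step 3 | (2S,3S,4R)-4-[3-(benzyloxy)-4,5-dimethoxyphenyl]-4-hydroxy-N-methoxy-N,2,3-trimethylbutanamide | COc1cc([C@H](O)[C@@H](C)[C@H](C)C(=O)N(C)OC)cc(OCc2ccccc2)c1OC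
F7 | step 3 | (2S,3S,4R)-4-[3-(benzyloxy)-4,5-dimethoxyphenyl]-4-[(tert-butyldimethylsilyl)oxy]-N-methoxy-N,2,3-trimethylbutanamide | COc1cc([C@H](O[Si](C)(C)C(C)(C)C)[C@@H](C)[C@H](C)C(=O)N(C)OC)cc(OCc2ccccc2)c1OC
F8 | step 3 | (2S,3S,4R)-4-[3-(benzyloxy)-4,5-dimethoxyphenyl]-4-[(tert-butyldimethylsilyl)oxy]-2,3-dimethyl-1-(3,4,5-trimethoxyphenyl)butan-1-one | COc1cc([C@H](O[Si](C)(C)C(C)(C)C)[C@@H](C)[C@H](C)C(=O)c2cc(OC)c(OC)c(OC)c2)cc(OCc3ccccc3)c1OC
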